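Count the nucleophile in pairs before you look at any rate constant of this flask.

electrophile 0.18 M; solid nucleophile 0.270 M; time 5.0 min

    electrophile + nucleophile → acid set free + product (k1 = 1.48 L mol⁻¹ s⁻¹)
    nucleophile + acid set free ⇌ protonated nucleophile, settled at all times (K2 = 3800 L mol⁻¹)
    solid nucleophile ⇌ nucleophile, rate k3*(cs3 - [nucleophile]) while solid is left; crystals form when [nucleophile] > cs3 (cs3 = 0.13 M, k3 = 0.0865 s⁻¹)
    electrophile ⇌ dormant form (K4 = 2.18, k4 = 0.0667 s⁻¹)

- as a solid, counted per litre of solution: solid nucleophile
- at the start none of the solid nucleophile is in solution
- what has gone from electrophile into another species counts as reacted, even if it can come back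
- run time (flask): 5.0 min

- part of the electrophile that has reacted at 5.0 min
- share of free nucleophile in free nucleophile and protonated nucleophile together, at 5.0 min

Each product sets free one acid, and as long as step 2 binds that acid to a second nucleophile, a product costs two nucleophile. The pair mark, the solid nucleophile charged divided by twice the electrophile charged, is the share of the electrophile that becomes product at that full price: 75.0%. By this count the opposite outcome, nucleophile outlasting the electrophile, asks for a pair mark above one, so a charge above 0.360 M. This flask holds 0.270 M, less than that, which makes the solid nucleophile the limiting reagent.

Step 1 alone, at the charged concentrations, gives the nucleophile a half-life of 2.6 s, and the solid, dissolving at its fastest rate, needs 24.0 s; both are short against the run of 5.0 min, so you expect this flask to reach the mark early. You take the electrophile beyond the mark to be shared with its dormant form, and that balance has a relaxation half-life of 0.119 min, also short against the run. So you reckon 7.86% of the charge left unbound and commit to 92.1% reacted. For the free share, this reckoning gives no number.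

The forecast gives 93.7% and 1.3%, reasoning that “the 0.27 M of nucleophile is used up after about 0.135 M of product”. Its reacted part stands 1.6 percentage points above your reckoning.

The flask gives 93.8% and 1.32%, and the forecast held. The hold-up by the crawl of the solid into solution makes no difference to the reacted part. At 5.00 min this flask has 0% of its solid nucleophile left, and its product stands at 80.0%, above the pair mark of 75.0%, with 0.0197 M of acid set free standing unbound. In the neighbour flask with 0.45 M of electrophile the pair mark falls to 30.0%, and at 5.00 min its product stands at 37.1% of that charge.

(Its constants are those of an exercise; the run is a simulation.)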